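**Plan**
- Numbering (eudesmane): ring A is C1–C5 plus C10 (ester on C3, carbinol C4, angular methyl on C10); ring B is C5–C10 (ketone C8, side chain C11 on C7); β is the face of the C10 methyl group.
- Retrosynthetic cuts, last-made bond first: the C3–O acyl bond; O–C11 together with the C6=C7 unsaturation (oxygen ene reaction); C7–C11 (aldol with acetone); the C3–O and C4–O bonds (cis-dihydroxylation of a 3-ene); C9–C10 (key step); C8–C9 (diazoketone); C6–C7 (olefination).
- Enabling feature: ring A carries oxygen at C3, methyl at C4, the ring-B carbon C6 on C5 and methyl at C10, with C10 para to the C3 oxygen. Ring A is therefore a 3-substituted 2,4-dimethylphenol, and a C9 carbenoid on the C6–C7–C8 tether can bond to C10 with dearomatisation.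
- Forward order: ring A is the benzene ring of 2,6-dimethylbenzaldehyde; the C6–C9 chain is grown on it; ring B closes in the dearomatising step; ring A is then reduced and oxygenated, and the C7 side chain and the ester are added last.
- Stereochemistry: C10 from the chiral dirhodium catalyst; C5 from Li/NH3 reduction (H trans to the C10 methyl); C3 and C4 together from OsO4 on the α face, opposite the C10 methyl.

Key step: step 7

Assumption: Rh2(PTTL)4 (dirhodium tetrakis[N-phthaloyl-tert-leucinate]) is taken to mean the enantiomer that gives the (S)-dienone 13.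

**Route**

Step 1
Reactants: 1 2,6-dimethylbenzaldehyde
Product: 2 2,6-dimethyl-3-nitrobenzaldehyde
Conditions: fuming HNO3 (1.05 equiv), conc. H2SO4, −10 → 0 °C
Reagents that add atoms: nitric acid, O[N+](=O)[O-]
Why: Electrophilic aromatic nitration in which both methyl groups (ortho/para) and the formyl group (meta) direct to the same carbon, the 3- and 5-positions being equivalent.

Step 2
Reactants: 2 2,6-dimethyl-3-nitrobenzaldehyde; 3 triethyl phosphonoacetate
Product: 4 ethyl (E)-3-(2,6-dimethyl-3-nitrophenyl)prop-2-enoate
Conditions: NaH, THF, 0 °C → rt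
Reagents that add atoms: none
Why: Horner–Wadsworth–Emmons olefination of the aryl aldehyde with the stabilised phosphonate anion forms the C6–C7 bond as the E-cinnamate.

Step 3
Reactants: 4 ethyl (E)-3-(2,6-dimethyl-3-nitrophenyl)prop-2-enoate
Product: 5 ethyl 3-(3-amino-2,6-dimethylphenyl)propanoate
Conditions: H2 (3 atm), Pd/C (10 wt%), EtOH, rt
Reagents that add atoms: none
Why: Heterogeneous catalytic hydrogenation saturates the conjugated alkene and reduces the nitro group to the aniline in one operation while the ester is untouched.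

Step 4
Reactants: 5 ethyl 3-(3-amino-2,6-dimethylphenyl)propanoate
Product: 8 3-(3-hydroxy-2,6-dimethylphenyl)propanoic acid, via arenediazonium hydrogen sulfate 6 (not isolated), via hydroxy ester 7 (not isolated)
Conditions: NaNO2 (1.05 equiv), 2 M H2SO4, 0–5 °C; then added dropwise to refluxing 3 M H2SO4, reflux 2 h
Reagents that add atoms: water, O
Why: Diazotisation followed by thermal hydroxydediazoniation in hot dilute H2SO4 installs the C3 oxygen, and the same hot aqueous acid hydrolyses the ethyl ester so that the hydroxy acid is obtained directly.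

Step 5
Reactants: 8 3-(3-hydroxy-2,6-dimethylphenyl)propanoic acid; 9 trimethylsilyldiazomethane
Product: 11 3-(4-diazo-3-oxobutyl)-2,4-dimethylphenyl ethyl carbonate, via mixed carbonic anhydride 10 (not isolated)
Conditions: ClCO2Et (2.2 equiv), Et3N (2.3 equiv), THF, −15 °C; filtration; then 9 (2.5 equiv), MeCN, 0 °C → rt
Reagents that add atoms: ethyl chloroformate, CCOC(Cl)=O
Why: Ethyl chloroformate activates the acid as a mixed carbonic anhydride and at the same time masks the phenol as its ethyl carbonate, and C-acylation of trimethylsilyldiazomethane by the anhydride with loss of the silyl group (Arndt–Eistert-type diazoketone synthesis) forms the C8–C9 bond.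

Step 6
Reactants: 11 3-(4-diazo-3-oxobutyl)-2,4-dimethylphenyl ethyl carbonate
Product: 12 1-diazo-4-(3-hydroxy-2,6-dimethylphenyl)butan-2-one
Conditions: K2CO3 (0.2 equiv), MeOH, 0 °C → rt; aq. NH4Cl
Reagents that add atoms: none
Why: Base-catalysed transesterification with methanol cleaves the activated aryl carbonate and leaves the base-stable α-diazoketone intact.

Step 7
Reactants: 12 1-diazo-4-(3-hydroxy-2,6-dimethylphenyl)butan-2-one
Product: 13 (10S)-11,12,13-trinoreudesma-1,4-diene-3,8-dione [(4aS)-1,4a-dimethyl-7,8-dihydronaphthalene-2,6(4aH,5H)-dione]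
Conditions: Rh2(PTTL)4 (1 mol %, whichever enantiomer leads to the 10S dienone), CH2Cl2, −20 °C, 12 added by syringe pump at high dilution
Reagents that add atoms: none
Why: Proposed new method: N2 loss gives an electrophilic rhodium carbenoid at C9 that is attacked by the phenol π-system at C10 (directly as an arenium-type zwitterion, or through the C5–C9–C10 norcaradiene whose vinylogous donor–acceptor cyclopropane opens at C5–C9), and loss of the phenolic proton with protonation at C9 releases the cross-conjugated dienone and the catalyst. The closest known reaction types are the acid- or Rh2(OAc)4-promoted para-alkylation of phenolic diazoketones to racemic fused cyclohexadienones, the enantioselective carbenoid dearomatisation of phenols to spirodienones and the enantioselective intramolecular Büchner reaction of 1-diazo-4-arylbutan-2-ones. Ring B closes as a six-membered ring by attack of the arene carbon ortho to the tether (6-endo with respect to the C5=C10 π-bond, the metal-bearing carbon C9 becoming a ring member), the only other carbons within reach being C5 itself and C4. The single new stereocentre C10 is set by the chiral carboxylate pocket of Rh2(PTTL)4, which decides the face of the arene that the tethered carbenoid meets, there being no other stereocentre in 12. The step needs C10 over C4 attack and C-alkylation over O–H insertion or cycloheptatriene formation: C10 is para to the free hydroxyl and flanked by C1–H whereas C4 is wedged between the tether and the C3 oxygen and would give the less stable linearly conjugated dienone, the methyl groups on both C4 and C10 exclude rearomatising substitution, the hydroxyl cannot reach C9 intramolecularly, and slow addition at high dilution suppresses intermolecular O–H insertion and carbene dimerisation.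

Step 8
Reactants: 13 (10S)-11,12,13-trinoreudesma-1,4-diene-3,8-dione
Product: 14 (10R)-11,12,13-trinoreudesm-4-ene-3,8-dione
Conditions: H2 (1 atm), RhCl(PPh3)3 (5 mol %), toluene, rt
Reagents that add atoms: none
Why: Homogeneous hydrogenation with RhCl(PPh3)3 discriminates on steric grounds between the disubstituted C1=C2 alkene and the tetrasubstituted C4=C5 alkene, as in the 1,2-reduction of santonin-type cross-conjugated dienones.

Step 9
Reactants: 14 (10R)-11,12,13-trinoreudesm-4-ene-3,8-dione
Product: 15 (10R)-8,8-(ethylenedioxy)-11,12,13-trinoreudesm-4-en-3-one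
Conditions: (TMSOCH2)2 (1.2 equiv), TMSOTf (3 mol %), CH2Cl2, −78 → −20 °C; pyridine quench
Reagents that add atoms: 1,2-bis(trimethylsilyloxy)ethane, C[Si](C)(C)OCCO[Si](C)(C)C
Why: Aprotic silyl-transfer ketalisation (Noyori conditions) protects the saturated C8 ketone selectively, the conjugated tetrasubstituted C3 enone being far less electrophilic.

Step 10
Reactants: 15 (10R)-8,8-(ethylenedioxy)-11,12,13-trinoreudesm-4-en-3-one
Product: 17 8,8-(ethylenedioxy)-11,12,13-trinor-5α-eudesm-3-en-3-yl trifluoromethanesulfonate, via lithium enolate 16 (not isolated)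
Conditions: Li (2.2 equiv), t-BuOH (1.0 equiv), NH3(l)/THF, −78 → −33 °C; NH3 evaporated; PhNTf2 (1.5 equiv), THF, 0 °C → rt
Reagents that add atoms: N-phenylbis(trifluoromethanesulfonimide), O=S(=O)(N(c1ccccc1)S(=O)(=O)C(F)(F)F)C(F)(F)F
Why: Dissolving-metal reduction of the enone protonates C5 axially to give the trans-fused decalin (5α-H, anti to the C10 methyl), and the regiodefined C3–C4 lithium enolate is O-sulfonylated to the enol triflate.

Step 11
Reactants: 17 8,8-(ethylenedioxy)-11,12,13-trinor-5α-eudesm-3-en-3-yl trifluoromethanesulfonate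
Product: 19 11,12,13-trinor-5α-eudesm-3-en-8-one, via ketal alkene 18 (not isolated)
Conditions: Pd(OAc)2 (5 mol %), PPh3 (10 mol %), HCO2H (2 equiv), Bu3N (3 equiv), DMF, 60 °C; then 1 M HCl, THF, rt
Reagents that add atoms: water, O
Why: Palladium-catalysed formate reduction of the enol triflate (oxidative addition to zerovalent palladium, exchange of triflate for formate, loss of CO2 and reductive elimination of C–H) gives the 3-ene, and the aqueous acid of the second stage hydrolyses the ketal without moving the trisubstituted alkene.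

Step 12
Reactants: 19 11,12,13-trinor-5α-eudesm-3-en-8-one; 20 acetone
Product: 22 11-hydroxy-5α-eudesm-3-en-8-one (C7 epimers), via lithium enolate 21 (not isolated)
Conditions: LiN(i-Pr)2 (1.1 equiv), THF, −78 °C; ZnCl2 (1.1 equiv); 20 (3 equiv), −78 → −40 °C; aq. NH4Cl
Reagents that add atoms: none
Why: Kinetic deprotonation of the C8 ketone occurs at C7 because C9 is shielded by the adjacent quaternary C10, and the zinc-modified enolate adds to acetone in a directed aldol reaction whose new C7 stereocentre is erased in the next step.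

Step 13
Reactants: 22 11-hydroxy-5α-eudesm-3-en-8-one
Product: 24 5α-eudesma-3,7(11)-dien-8-one, via tertiary mesylate 23 (not isolated)
Conditions: MsCl (2 equiv), Et3N (5 equiv), CH2Cl2, 0 °C → rt
Reagents that add atoms: none
Why: Sulfonylation of the tertiary aldol hydroxyl followed by E1cB elimination through the C7 enolate gives the conjugated isopropylidene ketone.

Step 14
Reactants: 24 5α-eudesma-3,7(11)-dien-8-one
Product: 25 3α,4α-dihydroxy-5α-eudesm-7(11)-en-8-one
Conditions: OsO4 (2 mol %), NMO (1.5 equiv), acetone/H2O (8:1), 0 °C → rt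
Reagents that add atoms: osmium tetroxide (catalytic oxygen carrier), O=[Os](=O)(=O)=O; N-methylmorpholine N-oxide, C[N+]1([O-])CCOCC1; water, O
Why: Catalytic OsO4 dihydroxylation is a suprafacial [3+2] addition that takes the electron-rich trisubstituted 3-ene in preference to the tetrasubstituted enone and approaches from the α face, away from the axial C10 methyl group, so that the C3 and C4 hydroxyls are both α and cis.

Step 15
Reactants: 25 3α,4α-dihydroxy-5α-eudesm-7(11)-en-8-one
Product: 27 3α,4α,11-trihydroxy-5α-eudesm-6-en-8-one, via allylic hydroperoxide 26 (not isolated)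
Conditions: O2, tetraphenylporphyrin (1 mol %), visible light, CH2Cl2, 0 °C; then PPh3 (1.2 equiv), 0 °C → rt
Reagents that add atoms: dioxygen, O=O
Why: The Schenck ene reaction of singlet oxygen with the s-cis enone follows the geminal rule for α,β-unsaturated carbonyl compounds (hydrogen taken from C6 on the α-carbon substituent, oxygen delivered to C11), as in the photooxygenation of pulegone, and PPh3 reduces the hydroperoxide to the tertiary alcohol.

Step 16
Reactants: 27 3α,4α,11-trihydroxy-5α-eudesm-6-en-8-one; 28 3-methylbut-2-enoyl chloride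
Product: 29 (3R,4S,5R,10R)-4,11-dihydroxy-8-oxoeudesm-6-en-3-yl 3-methylbut-2-enoate (CNP0175033.1)
Conditions: 28 (1.5 equiv), pyridine (3 equiv), DMAP (0.1 equiv), CH2Cl2, 0 °C → rt
Reagents that add atoms: none
Why: DMAP-catalysed acylation through the acylpyridinium ion esterifies the only secondary hydroxyl, the tertiary hydroxyls at C4 and C11 being too hindered to react and the weak base leaving C5 untouched.

**Compound list**

1 | 2,6-dimethylbenzaldehyde | Cc1cccc(C)c1C=O | starting material
2 | 2,6-dimethyl-3-nitrobenzaldehyde | Cc1ccc([N+](=O)[O-])c(C)c1C=O | intermediate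
3 | triethyl phosphonoacetate | CCOC(=O)CP(=O)(OCC)OCC | starting material
4 | ethyl (E)-3-(2,6-dimethyl-3-nitrophenyl)prop-2-enoate | CCOC(=O)/C=C/c1c(C)ccc([N+](=O)[O-])c1C | intermediate
5 | ethyl 3-(3-amino-2,6-dimethylphenyl)propanoate | CCOC(=O)CCc1c(C)ccc(N)c1C | intermediate
6 | 3-(3-ethoxy-3-oxopropyl)-2,4-dimethylbenzenediazonium hydrogen sulfate | CCOC(=O)CCc1c(C)ccc([N+]#N)c1C.OS(=O)(=O)[O-] | intermediate
7 | ethyl 3-(3-hydroxy-2,6-dimethylphenyl)propanoate | CCOC(=O)CCc1c(C)ccc(O)c1C | intermediate
8 | 3-(3-hydroxy-2,6-dimethylphenyl)propanoic acid | OC(=O)CCc1c(C)ccc(O)c1C | intermediate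
9 | trimethylsilyldiazomethane | C[Si](C)(C)C=[N+]=[N-] | starting material
10 | 3-[3-(ethoxycarbonyloxy)-2,6-dimethylphenyl]propanoic ethyl carbonic anhydride | CCOC(=O)OC(=O)CCc1c(C)ccc(OC(=O)OCC)c1C | intermediate
11 | 3-(4-diazo-3-oxobutyl)-2,4-dimethylphenyl ethyl carbonate | CCOC(=O)Oc1ccc(C)c(CCC(=O)C=[N+]=[N-])c1C | intermediate
12 | 1-diazo-4-(3-hydroxy-2,6-dimethylphenyl)butan-2-one | Cc1ccc(O)c(C)c1CCC(=O)C=[N+]=[N-] | intermediate
13 | (10S)-11,12,13-trinoreudesma-1,4-diene-3,8-dione (cross-conjugated ring A dienone, ring B ketone, 10β-methyl) | CC1=C2CCC(=O)C[C@@]2(C)C=CC1=O | intermediate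
14 | (10R)-11,12,13-trinoreudesm-4-ene-3,8-dione | CC1=C2CCC(=O)C[C@@]2(C)CCC1=O | intermediate
15 | (10R)-8,8-(ethylenedioxy)-11,12,13-trinoreudesm-4-en-3-one | CC1=C2CCC3(OCCO3)C[C@@]2(C)CCC1=O | intermediate
16 | lithium 8,8-(ethylenedioxy)-11,12,13-trinor-5α-eudesm-3-en-3-olate (trans-fused, 10β-methyl) | [Li+].[O-]C1=C(C)[C@@H]2CCC3(OCCO3)C[C@@]2(C)CC1 | intermediate
17 | 8,8-(ethylenedioxy)-11,12,13-trinor-5α-eudesm-3-en-3-yl trifluoromethanesulfonate | FC(F)(F)S(=O)(=O)OC1=C(C)[C@@H]2CCC3(OCCO3)C[C@@]2(C)CC1 | intermediate
18 | 8,8-(ethylenedioxy)-11,12,13-trinor-5α-eudesm-3-ene | C1=C(C)[C@@H]2CCC3(OCCO3)C[C@@]2(C)CC1 | intermediate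
19 | (5R,10R)-11,12,13-trinor-5α-eudesm-3-en-8-one | C1=C(C)[C@@H]2CCC(=O)C[C@@]2(C)CC1 | intermediate
20 | acetone | CC(C)=O | starting material
21 | lithium 11,12,13-trinor-5α-eudesma-3,7-dien-8-olate | C1=C(C)[C@@H]2CC=C([O-])C[C@@]2(C)CC1.[Li+] | intermediate
22 | 11-hydroxy-5α-eudesm-3-en-8-one (C7 configuration not controlled, removed in step 13) | C1=C(C)[C@@H]2CC(C(C)(C)O)C(=O)C[C@@]2(C)CC1 | intermediate
23 | 11-(methanesulfonyloxy)-5α-eudesm-3-en-8-one | C1=C(C)[C@@H]2CC(C(C)(C)OS(C)(=O)=O)C(=O)C[C@@]2(C)CC1 | intermediate
24 | 5α-eudesma-3,7(11)-dien-8-one | C1=C(C)[C@@H]2CC(=C(C)C)C(=O)C[C@@]2(C)CC1 | intermediate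
25 | 3α,4α-dihydroxy-5α-eudesm-7(11)-en-8-one (4β-methyl) | O[C@@H]1CC[C@]2(C)CC(=O)C(=C(C)C)C[C@H]2[C@]1(C)O | intermediate
26 | 11-hydroperoxy-3α,4α-dihydroxy-5α-eudesm-6-en-8-one | O[C@@H]1CC[C@]2(C)CC(=O)C(C(C)(C)OO)=C[C@H]2[C@]1(C)O | intermediate
27 | 3α,4α,11-trihydroxy-5α-eudesm-6-en-8-one | O[C@@H]1CC[C@]2(C)CC(=O)C(C(C)(C)O)=C[C@H]2[C@]1(C)O | intermediate
28 | 3-methylbut-2-enoyl chloride | CC(C)=CC(Cl)=O | starting material
29 | (3R,4S,5R,10R)-4,11-dihydroxy-8-oxoeudesm-6-en-3-yl 3-methylbut-2-enoate (3α-ester, 4α-OH, 5α-H, 10β-methyl) | CC(C)=CC(=O)O[C@@H]1CC[C@]2(C)CC(=O)C(C(C)(C)O)=C[C@H]2[C@]1(C)O | target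

**Step count**

Total: 16 steps. Longest linear sequence: 16 steps (1 → 29).

**Steps most likely to fail**

1. Step 7 (proposed new method). The carbenoid may be diverted (bonding to C4, ring expansion to a cycloheptatrienone, intermolecular O–H insertion), or the catalyst may discriminate poorly between the two faces at C10. The fallback sets out from 12 and returns at 13. CF3CO2H in CH2Cl2 at −20 °C protonates the diazo carbon, and the resulting alkanediazonium ion is captured by C10 of the phenol, the known acid-promoted para-alkylation of phenolic diazoketones. This should give racemic 11,12,13-trinoreudesma-1,4-diene-3,8-dione F1. Preparative chromatography on a chiral stationary phase (cellulose tris(3,5-dimethylphenylcarbamate)) then delivers the (S)-enantiomer, which is 13.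

2. Step 15. Hydrogen may be abstracted from the C12/C13 methyl groups instead of C6, and slow oxygen uptake by the electron-poor alkene may lead to unselective oxidation on prolonged irradiation. The fallback sets out from 19 and returns at 27. The lithium enolate of 19 (LiN(i-Pr)2, THF, −78 °C) is selenenylated with PhSeCl (1.0 equiv) to give 7-(phenylselanyl)-11,12,13-trinor-5α-eudesm-3-en-8-one F2. A second deprotonation at C7 and addition to acetone 20 in the presence of ZnCl2 gives 11-hydroxy-7-(phenylselanyl)-5α-eudesm-3-en-8-one F3. Oxidation with H2O2/pyridine in CH2Cl2 forms the selenoxide, which can only eliminate syn towards C6–H because C11 bears no hydrogen, giving 11-hydroxy-5α-eudesma-3,6-dien-8-one F4. OsO4/NMO then dihydroxylates the isolated 3-ene from the α face in preference to the conjugated 6-ene and gives 27.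

3. Step 16. Acyl transfer to the axial C3 hydroxyl next to the C4 carbinol may be slow, and the base may isomerise the acyl chloride through its vinylketene so that the deconjugated 3-methylbut-3-enoate is transferred. The fallback sets out from 27 and returns at 29. Steglich esterification of 27 with (diethoxyphosphoryl)acetic acid (DCC, DMAP, CH2Cl2) gives 3α-[(diethoxyphosphoryl)acetoxy]-4α,11-dihydroxy-5α-eudesm-6-en-8-one F5. Horner–Wadsworth–Emmons olefination of F5 with acetone 20 (NaH, 1.05 equiv, THF, 0 °C → rt) then builds the 3-methylbut-2-enoate double bond on the ester already in place and gives 29.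

**Further compounds**

F1 | step 7 | racemic 11,12,13-trinoreudesma-1,4-diene-3,8-dione | CC1=C2CCC(=O)CC2(C)C=CC1=O
F2 | step 15 | 7-(phenylselanyl)-11,12,13-trinor-5α-eudesm-3-en-8-one | C1=C(C)[C@@H]2CC([Se]c3ccccc3)C(=O)C[C@@]2(C)CC1
F3 | step 15 | 11-hydroxy-7-(phenylselanyl)-5α-eudesm-3-en-8-one | C1=C(C)[C@@H]2CC([Se]c3ccccc3)(C(C)(C)O)C(=O)C[C@@]2(C)CC1
F4 | step 15 | 11-hydroxy-5α-eudesma-3,6-dien-8-one | C1=C(C)[C@@H]2C=C(C(C)(C)O)C(=O)C[C@@]2(C)CC1
F5 | step 16 | 3α-[(diethoxyphosphoryl)acetoxy]-4α,11-dihydroxy-5α-eudesm-6-en-8-one | CCOP(=O)(OCC)CC(=O)O[C@@H]1CC[C@]2(C)CC(=O)C(C(C)(C)O)=C[C@H]2[C@]1(C)O
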